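**Assumptions (one line each):** (i) The leuco form of naphthazarin reacts as its 2,3-dihydro-1,4-dione tautomer, a ketone-type aldol donor. (ii) The ProPhenol enantiomer that delivers the (S)-carbinol is chosen by screening; (S,S) is written here.

## Retrosynthetic overview
- Target isobutyryl alkannin **1** comes from side-chain O-acylation of alkannin **2**.
- Alkannin **2** comes from a direct catalytic asymmetric hydroxyalkylation of leuconaphthazarin **3** with 4-methylpent-3-enal **5**, followed by oxidation back to the quinone. This step breaks the C2/C3 symmetry of the naphthazarin core and sets the carbinol stereocentre.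
- **3** comes from reduction of naphthazarin **4**. **4** comes from hydroquinone **6** and maleic anhydride **7** by a double Friedel–Crafts acylation, which forms the only new ring, the quinone ring, first.
- Aldehyde **5** comes from 4-methylpent-3-en-1-ol **8**.

## Forward route

**Step 1**
Reactants: **6** hydroquinone; **7** maleic anhydride
Product: **4** naphthazarin (5,8-dihydroxy-1,4-naphthoquinone)
Conditions: AlCl3/NaCl melt, 180 °C, 10–20 min; then ice/HCl work-up
Reagents that add atoms: none (AlCl3 is a promoter and leaves no atoms)
Why: Intermolecular Friedel–Crafts acylation gives the 3-aroylacrylic acid, and a second intramolecular acylation ortho to the other OH closes the ring. C10H6O4 is reached with no external oxidant (C6H6O2 + C4H2O3 − H2O). No stereochemistry is involved.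

**Step 2**
Reactants: **8** 4-methylpent-3-en-1-ol
Product: **5** 4-methylpent-3-enal
Conditions: Dess–Martin periodinane, NaHCO3, CH2Cl2, 0 °C to rt, 1 h; use crude and cold
Reagents that add atoms: none
Why: Buffered Dess–Martin oxidation of a primary alcohol avoids acid or base that would push the β,γ-enal into conjugation.

**Step 3**
Reactants: **4** naphthazarin
Product: **3** leuconaphthazarin (5,8-dihydroxy-2,3-dihydronaphthalene-1,4-dione, tautomer of 1,4,5,8-tetrahydroxynaphthalene)
Conditions: Na2S2O4 (aq., degassed), EtOAc/H2O, rt, N2; extract, dry over Na2SO4 under N2, swap to dry degassed THF
Reagents that add atoms: none (only H is gained)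
Why: Dithionite performs a two-electron, two-proton reduction of the quinone to the leuco form. Its 2,3-dihydro-dione tautomer is the enolisable donor for the next step.

**Step 4**
Reactants: **3** leuconaphthazarin (2 equiv); **5** 4-methylpent-3-enal (1 equiv, slow addition)
Product: **2** alkannin, (S)-5,8-dihydroxy-2-(1-hydroxy-4-methylpent-3-enyl)-1,4-naphthoquinone
Conditions: (S,S)-ProPhenol (10 mol %) with Et2Zn (20 mol %), Ph3P=S, 4 Å MS, THF, −20 °C, N2, 48 h; then activated MnO2 (10 equiv), 0 °C, 1 h
Reagents that add atoms: none beyond the listed reactants (MnO2 only removes H)
Why: This is a direct catalytic asymmetric aldol (Marschalk-type hydroxyalkylation).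
- **Proposed new method:** The peri-phenoxide/ketone of **3** binds the dinuclear Zn-ProPhenol and forms a chelated zinc enolate at C2. The aldehyde is activated at the second Zn and adds through a closed Zimmerman–Traxler-type transition state, which fixes the carbinol face.
- The aldol adduct tautomerises to the leuco aromatic and is oxidised in the same pot by MnO2 to the quinone. The carbinol centre is untouched by the oxidation.
- The closest known chemistry is Zn-ProPhenol aldol of hydroxy-aryl ketones with aliphatic aldehydes, plus the Marschalk reaction of leucoquinones with aldehydes.
- The Zn alkoxide chelate and the low temperature are meant to suppress dehydration to the o-quinone methide, which would lead to racemisation or the deoxy (Marschalk) product.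

**Step 5**
Reactants: **2** alkannin; **9** isobutyric acid
Product: **1** isobutyryl alkannin
Conditions: EDC·HCl, DMAP (cat.), CH2Cl2, 0 °C, dark, 2 h
Reagents that add atoms: isobutyric acid **9**, CC(C)C(=O)O
Why: Steglich-type esterification acylates only the free secondary alcohol. The peri-phenols are hydrogen-bonded to the quinone C=O and are poorly nucleophilic. No C–O bond at the stereocentre is broken, so the configuration is retained.

## Checks
- Target SMILES re-read: it is the (S)-carbinol, with the quinone C2 bearing CH(OC(=O)iPr)CH2CH=CMe2 and the 5,8-OH groups. Alkannin **2** has the same neighbour order and the same CIP priorities (O > quinone C > CH2 > H), so it is (S).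
- Atom balance in step 4: C10H8O4 + C6H10O → C16H18O5, then −2H → C16H16O5 (alkannin). Step 5 adds isobutyryl (C4H6O), giving C20H22O6, the target.
- Functional groups: the prenyl alkene survives steps 2 to 5 (no acid, hydrogenation or peracid is used). The phenols are unprotected throughout, and the steps are chosen so they do not interfere.
- The single stereocentre is set in step 4 and is not touched in step 5.

## Compound list
1 | isobutyryl alkannin | CC(C)=CC[C@H](OC(=O)C(C)C)C1=CC(=O)c2c(O)ccc(O)c2C1=O | target
2 | alkannin, (S)-5,8-dihydroxy-2-(1-hydroxy-4-methylpent-3-enyl)-1,4-naphthoquinone | CC(C)=CC[C@H](O)C1=CC(=O)c2c(O)ccc(O)c2C1=O | intermediate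
3 | leuconaphthazarin (2,3-dihydro-5,8-dihydroxynaphthalene-1,4-dione tautomer) | O=C1CCC(=O)c2c(O)ccc(O)c12 | intermediate
4 | naphthazarin | O=C1C=CC(=O)c2c(O)ccc(O)c12 | intermediate
5 | 4-methylpent-3-enal | CC(C)=CCC=O | intermediate
6 | hydroquinone | Oc1ccc(O)cc1 | starting material
7 | maleic anhydride | O=C1C=CC(=O)O1 | starting material
8 | 4-methylpent-3-en-1-ol | CC(C)=CCCO | starting material
9 | isobutyric acid | CC(C)C(=O)O | starting material

**Total steps:** 5. **Longest linear sequence:** 4 (steps 1, 3, 4, 5).

## Three steps most likely to fail
1. **Step 4 (asymmetric hydroxyalkylation).** Risks are low ee, retro-aldol, self-aldol or isomerisation of the enal, and dehydration through the quinone methide.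
   - Fallback: make racemic alkannin by the same Marschalk-type coupling (Na2S2O4, base, aldehyde). Then resolve and acylate in one operation by lipase-catalysed transesterification with vinyl isobutyrate, which gives (S)-ester **1** directly.
2. **Step 5 (esterification).** Risks are acylation of a peri-OH and partial racemisation through quinone-methide-type ionisation.
   - Fallback: use lipase-mediated acylation with vinyl isobutyrate (neutral, phenol-blind) on enantioenriched **2**.
3. **Step 1 (AlCl3/NaCl melt).** Risks are moderate yield and tar formation.
   - Fallback: buy naphthazarin, or build the quinone ring by Diels–Alder chemistry on a 2-substituted benzoquinone followed by aromatisation/oxidation.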